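Ring A is numbered C1 (C=O), C2 (allyl), C3, C4 (quaternary C–OMe), C5 (C–OMe), C6; the side chain is C8 (CHMe) and C7 (ArCH2). The adjacent oxygens on C4 and C5 are a masked α-ketol, so the C4–C5 bond is made by a carbene-catalysed crossed benzoin: the aldehyde carbon C5 of an acyclic (Z)-enone aldehyde becomes an acyl-anion equivalent and adds to the C4 ketone, closing ring A and setting the C4 carbinol in one operation. The precursor 22 carries C8 (Evans alkylation), a single C1 silyl ether (transfer hydrogenation) and the Z-alkene (directed allylmagnesiation). Enolate O-methylation at C5, desilylation and C1 oxidation finish the dienone regiospecifically.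

Key step: step 13

Assumption: the face of the C4 carbonyl that the chosen triazolium enantiomer exposes is taken from the usual shielding model and is untested for an enone ketone; the mirror-image salt is made in the same way.
Design remark: C1 is carried as the single (R) epimer although it ends as the carbonyl, so that one substrate diastereomer reaches step 13; both silyl ethers are triisopropylsilyl (TIPS) so that one fluoride treatment removes them.

Step 1
Reactants: 1 vanillin
Product: 2 3-methoxy-4-(triisopropylsilyloxy)benzaldehyde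
Conditions: TIPSCl, imidazole, DMF, 23 °C
Reagents that add atoms: chlorotriisopropylsilane, CC(C)[Si](Cl)(C(C)C)C(C)C
Why: Imidazole-mediated silylation of the phenol (silyl ether formation) gives a TIPS ether that should withstand borohydride, enolates, organolithiums and mild acid and is kept to the end.

Step 2
Reactants: 2 3-methoxy-4-(triisopropylsilyloxy)benzaldehyde
Product: 3 [3-methoxy-4-(triisopropylsilyloxy)phenyl]methanol
Conditions: NaBH4, MeOH, 0 °C
Reagents that add atoms: none
Why: Borohydride reduction of the aryl aldehyde to the benzylic alcohol leaves the aryl silyl ether untouched at 0 °C.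

Step 3
Reactants: 3 [3-methoxy-4-(triisopropylsilyloxy)phenyl]methanol
Product: 4 [4-(bromomethyl)-2-methoxyphenoxy]triisopropylsilane
Conditions: CBr4, PPh3, CH2Cl2, 0 °C
Reagents that add atoms: tetrabromomethane, BrC(Br)(Br)Br
Why: Appel bromination converts the benzylic alcohol into the bromide under neutral conditions that spare the silyl ether, and the electron-rich bromide is used at once.

Step 4
Reactants: 5 (S)-4-benzyl-3-propionyloxazolidin-2-one; 4 [4-(bromomethyl)-2-methoxyphenoxy]triisopropylsilane
Product: 7 (S)-4-benzyl-3-{(2R)-3-[3-methoxy-4-(triisopropylsilyloxy)phenyl]-2-methylpropanoyl}oxazolidin-2-one, via sodium enolate 6 (not isolated)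
Conditions: NaN(SiMe3)2, THF, −78 °C; then 4, −78 → −30 °C
Reagents that add atoms: none
Why: Evans asymmetric alkylation, in which the chelated (Z)-enolate is alkylated on the face away from the benzyl group of the oxazolidinone, sets C8 as (R).

Step 5
Reactants: 7 (S)-4-benzyl-3-{(2R)-3-[3-methoxy-4-(triisopropylsilyloxy)phenyl]-2-methylpropanoyl}oxazolidin-2-one
Product: 8 (2R)-N-methoxy-3-[3-methoxy-4-(triisopropylsilyloxy)phenyl]-N,2-dimethylpropanamide
Conditions: MeNH(OMe)·HCl, AlMe3, CH2Cl2, −10 → 0 °C; aq KNaC4H4O6 (potassium sodium tartrate)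
Reagents that add atoms: N,O-dimethylhydroxylamine hydrochloride, CNOC.Cl
Why: Weinreb transamination, in which the aluminium amide attacks the exocyclic imide carbonyl without enolising C8, releases the auxiliary for recovery.

Step 6
Reactants: 9 methyl 3,3-dimethoxypropanoate
Product: 10 N,3,3-trimethoxy-N-methylpropanamide
Conditions: MeNH(OMe)·HCl, i-PrMgCl, THF, −20 → 0 °C
Reagents that add atoms: N,O-dimethylhydroxylamine hydrochloride, CNOC.Cl
Why: Aminolysis of the ester by the magnesium amide of N,O-dimethylhydroxylamine (Weinreb amide synthesis) proceeds under basic conditions to which the acetal is inert.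

Step 7
Reactants: 11 ethynyltrimethylsilane; 10 N,3,3-trimethoxy-N-methylpropanamide
Product: 13 5,5-dimethoxy-1-(trimethylsilyl)pent-1-yn-3-one, via lithium acetylide 12 (not isolated)
Conditions: 11, n-BuLi, THF, −78 °C; then 10, −78 → 0 °C; NH4Cl aq
Reagents that add atoms: none
Why: Weinreb ketone synthesis, in which the chelated tetrahedral adduct does not collapse before the quench, lets the acetylide add only once and gives the ynone.

Step 8
Reactants: 13 5,5-dimethoxy-1-(trimethylsilyl)pent-1-yn-3-one
Product: 15 (3R)-5,5-dimethoxypent-1-yn-3-ol, via silylated alkynol 14 (not isolated)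
Conditions: Ru[(R,R)-TsNCHPhCHPhNH](η6-p-cymene) (1 mol%), i-PrOH, 25 °C; then K2CO3, MeOH, 0 °C
Reagents that add atoms: none
Why: Noyori asymmetric transfer hydrogenation of an alkynyl ketone, in which the alkyne takes the place of the aryl group in the CH–π transition state so that the (R,R)-catalyst should give the (R)-carbinol C1, is followed by base-catalysed methanolysis of the alkynyl C–Si bond.

Step 9
Reactants: 15 (3R)-5,5-dimethoxypent-1-yn-3-ol; 16 allylmagnesium bromide
Product: 18 (3R,4Z)-4-(iodomethylidene)-1,1-dimethoxyhept-6-en-3-ol, via alkenylmagnesium alkoxide 17 (not isolated)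
Conditions: 16 (3.5 equiv), Et2O, 0 °C → reflux; then I2, THF, −78 → 0 °C
Reagents that add atoms: iodine, II
Why: Hydroxyl-directed anti-carbomagnesiation of the propargylic alkoxide (allylic Grignard reagents need no copper) puts allyl on C2 and magnesium on C3 inside a five-membered chelate, and iodinolysis with retention leaves iodine cis to C1, which fixes the later Z-enone geometry.

Step 10
Reactants: 18 (3R,4Z)-4-(iodomethylidene)-1,1-dimethoxyhept-6-en-3-ol
Product: 19 {[(3R,4Z)-4-(iodomethylidene)-1,1-dimethoxyhept-6-en-3-yl]oxy}triisopropylsilane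
Conditions: TIPSOTf, 2,6-lutidine, CH2Cl2, −78 → −20 °C
Reagents that add atoms: triisopropylsilyl trifluoromethanesulfonate, CC(C)[Si](OS(=O)(=O)C(F)(F)F)(C(C)C)C(C)C
Why: Silyl triflate silylation of the hindered allylic alcohol at low temperature should leave the dimethyl acetal alone, and the bulky TIPS group is chosen because it resists 1,4 O-to-C migration in step 11 and the acid of step 12.

Step 11
Reactants: 19 {[(3R,4Z)-4-(iodomethylidene)-1,1-dimethoxyhept-6-en-3-yl]oxy}triisopropylsilane; 8 (2R)-N-methoxy-3-[3-methoxy-4-(triisopropylsilyloxy)phenyl]-N,2-dimethylpropanamide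
Product: 21 (2R,4Z,6R)-8,8-dimethoxy-1-[3-methoxy-4-(triisopropylsilyloxy)phenyl]-2-methyl-5-(prop-2-en-1-yl)-6-(triisopropylsilyloxy)oct-4-en-3-one, via alkenyllithium 20 (not isolated)
Conditions: 19, t-BuLi (2.1 equiv), Et2O, −78 °C; then 8, −78 → −30 °C; NH4Cl aq
Reagents that add atoms: none
Why: Iodine–lithium exchange with retention of alkene geometry followed by Weinreb ketone synthesis joins C3 to C4 with C1 cis to the ketone, the amide being added at −78 °C in ether to outrun silyl migration and enolisation at C8.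

Step 12
Reactants: 21 (2R,4Z,6R)-8,8-dimethoxy-1-[3-methoxy-4-(triisopropylsilyloxy)phenyl]-2-methyl-5-(prop-2-en-1-yl)-6-(triisopropylsilyloxy)oct-4-en-3-one
Product: 22 (3R,4Z,7R)-8-[3-methoxy-4-(triisopropylsilyloxy)phenyl]-7-methyl-6-oxo-4-(prop-2-en-1-yl)-3-(triisopropylsilyloxy)oct-4-enal
Conditions: PPTS (0.2 equiv), acetone–H2O (10:1), 40 °C
Reagents that add atoms: water, O
Why: Mild acid-catalysed hydrolysis (transacetalisation with acetone) of the dimethyl acetal should free aldehyde C5 while both TIPS ethers and the Z-enone persist, and the aldehyde is used without chromatography.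

Step 13
Reactants: 22 (3R,4Z,7R)-8-[3-methoxy-4-(triisopropylsilyloxy)phenyl]-7-methyl-6-oxo-4-(prop-2-en-1-yl)-3-(triisopropylsilyloxy)oct-4-enal
Product: 23 (3R,6S)-6-hydroxy-6-{(2R)-1-[3-methoxy-4-(triisopropylsilyloxy)phenyl]propan-2-yl}-4-(prop-2-en-1-yl)-3-(triisopropylsilyloxy)cyclohex-4-en-1-one
Conditions: (5aS,10bR)-2-(pentafluorophenyl)-5a,10b-dihydro-4H,6H-indeno[2,1-b][1,2,4]triazolo[4,3-d][1,4]oxazin-2-ium tetrafluoroborate (C18H11BF9N3O, 15 mol%), NaOAc (20 mol%), CH2Cl2, 23 °C
Reagents that add atoms: none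
Why: The triazolylidene freed by acetate adds to aldehyde carbon C5 and proton transfer gives the Breslow enaminol, whose nucleophilic C5 attacks the C4 ketone before the catalyst is expelled from the resulting alkoxide. This is the intramolecular aldehyde–ketone crossed benzoin known for chiral triazolium salts, applied here to an enone ketone. Ring A closes in the 6-exo-trig mode (C5 onto C4, carbonyl oxygen outside the ring), the Z-alkene holding both carbons within reach. The new C4 centre is set by the catalyst: attack on the Re face of the C4 carbonyl gives C4 (S), the indane backbone shielding one face of the enaminol while the ketone oxygen is hydrogen-bonded to the enol OH. C8 offers only a weak Felkin–Anh bias (methyl against arylmethyl) and that bias points to the Si face, so the catalyst has to overrule it, while the (1R) silyl ether can sit pseudoaxial, trans to the new hydroxyl and free of A(1,2) strain with the C2 allyl group. Chemoselectivity is needed against Stetter addition, aldol closure and β-elimination: only the aldehyde can form the acyl anion, addition to C2 would need a four-membered ring, and the weak base should keep the C6 enolate too scarce for the five-membered aldol, loss of the C1 silyloxy group or epimerisation at C8.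

Step 14
Reactants: 23 (3R,6S)-6-hydroxy-6-{(2R)-1-[3-methoxy-4-(triisopropylsilyloxy)phenyl]propan-2-yl}-4-(prop-2-en-1-yl)-3-(triisopropylsilyloxy)cyclohex-4-en-1-one
Product: 25 {[(1R,4S)-4,5-dimethoxy-4-{(2R)-1-[3-methoxy-4-(triisopropylsilyloxy)phenyl]propan-2-yl}-2-(prop-2-en-1-yl)cyclohexa-2,5-dien-1-yl]oxy}triisopropylsilane, via dipotassium dianion 24 (not isolated)
Conditions: KN(SiMe3)2 (2.5 equiv), THF–DMPU, −78 °C; then MeOTf (3 equiv), −78 → −40 °C
Reagents that add atoms: methyl trifluoromethanesulfonate, COS(=O)(=O)C(F)(F)F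
Why: Williamson methylation of the tertiary potassium alkoxide together with O-alkylation of the potassium enolate by the hard electrophile in a dipolar medium should give both methyl ethers, the enol ether position being unambiguous because C5 can enolise only towards C6 (C4 is quaternary) and the neighbouring C1 silyloxy group hindering C-methylation.

Step 15
Reactants: 25 {[(1R,4S)-4,5-dimethoxy-4-{(2R)-1-[3-methoxy-4-(triisopropylsilyloxy)phenyl]propan-2-yl}-2-(prop-2-en-1-yl)cyclohexa-2,5-dien-1-yl]oxy}triisopropylsilane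
Product: 26 (1R,4S)-4-[(2R)-1-(4-hydroxy-3-methoxyphenyl)propan-2-yl]-4,5-dimethoxy-2-(prop-2-en-1-yl)cyclohexa-2,5-dien-1-ol
Conditions: Bu4NF (3 equiv), THF, 0 → 23 °C; pH 7 phosphate buffer
Reagents that add atoms: none
Why: Fluoride-mediated cleavage of both silyl ethers runs under basic conditions that should leave the acid-labile enol ether and the doubly allylic alcohol intact.

Step 16
Reactants: 26 (1R,4S)-4-[(2R)-1-(4-hydroxy-3-methoxyphenyl)propan-2-yl]-4,5-dimethoxy-2-(prop-2-en-1-yl)cyclohexa-2,5-dien-1-ol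
Product: 27 (4S)-4-[(2R)-1-(4-hydroxy-3-methoxyphenyl)propan-2-yl]-4,5-dimethoxy-2-(prop-2-en-1-yl)cyclohexa-2,5-dien-1-one (CNP0370214.1)
Conditions: MnO2 (activated, 15 equiv), CH2Cl2, 23 °C
Reagents that add atoms: none
Why: MnO2 oxidation of the doubly allylic alcohol C1 (allylic alcohol oxidation on the oxide surface) should be much faster than attack on the phenol, as with hydroxycinnamyl alcohols, and gives the cross-conjugated dienone without touching C4 or C8.

Compound list
1 | vanillin (4-hydroxy-3-methoxybenzaldehyde) | O=Cc1ccc(O)c(OC)c1 | starting material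
2 | 3-methoxy-4-(triisopropylsilyloxy)benzaldehyde | O=Cc1ccc(O[Si](C(C)C)(C(C)C)C(C)C)c(OC)c1 | intermediate
3 | [3-methoxy-4-(triisopropylsilyloxy)phenyl]methanol | OCc1ccc(O[Si](C(C)C)(C(C)C)C(C)C)c(OC)c1 | intermediate
4 | [4-(bromomethyl)-2-methoxyphenoxy]triisopropylsilane | BrCc1ccc(O[Si](C(C)C)(C(C)C)C(C)C)c(OC)c1 | intermediate
5 | (S)-4-benzyl-3-propionyloxazolidin-2-one | CCC(=O)N1[C@@H](Cc2ccccc2)COC1=O | starting material
6 | sodium (Z)-enolate of 5 (formed in the flask) | C/C=C(\[O-])N1[C@@H](Cc2ccccc2)COC1=O.[Na+] | intermediate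
7 | (S)-4-benzyl-3-{(2R)-3-[3-methoxy-4-(triisopropylsilyloxy)phenyl]-2-methylpropanoyl}oxazolidin-2-one | C[C@H](Cc1ccc(O[Si](C(C)C)(C(C)C)C(C)C)c(OC)c1)C(=O)N1[C@@H](Cc2ccccc2)COC1=O | intermediate
8 | (2R)-N-methoxy-3-[3-methoxy-4-(triisopropylsilyloxy)phenyl]-N,2-dimethylpropanamide | CON(C)C(=O)[C@H](C)Cc1ccc(O[Si](C(C)C)(C(C)C)C(C)C)c(OC)c1 | intermediate
9 | methyl 3,3-dimethoxypropanoate | COC(CC(=O)OC)OC | starting material
10 | N,3,3-trimethoxy-N-methylpropanamide | CON(C)C(=O)CC(OC)OC | intermediate
11 | ethynyltrimethylsilane | C#C[Si](C)(C)C | starting material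
12 | lithium (trimethylsilyl)acetylide (formed in the flask) | [Li]C#C[Si](C)(C)C | intermediate
13 | 5,5-dimethoxy-1-(trimethylsilyl)pent-1-yn-3-one | COC(CC(=O)C#C[Si](C)(C)C)OC | intermediate
14 | (3R)-5,5-dimethoxy-1-(trimethylsilyl)pent-1-yn-3-ol (formed in the flask) | C[Si](C)(C)C#C[C@H](O)CC(OC)OC | intermediate
15 | (3R)-5,5-dimethoxypent-1-yn-3-ol | C#C[C@H](O)CC(OC)OC | intermediate
16 | allylmagnesium bromide | C=CC[Mg]Br | starting material
17 | bromomagnesium alkoxide of the (Z)-alkenylmagnesium bromide from 15 (Mg on C3 cis to C1; formed in the flask) | Br[Mg]/C=C(/CC=C)[C@H](O[Mg]Br)CC(OC)OC | intermediate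
18 | (3R,4Z)-4-(iodomethylidene)-1,1-dimethoxyhept-6-en-3-ol | I/C=C(/CC=C)[C@H](O)CC(OC)OC | intermediate
19 | {[(3R,4Z)-4-(iodomethylidene)-1,1-dimethoxyhept-6-en-3-yl]oxy}triisopropylsilane | I/C=C(/CC=C)[C@H](O[Si](C(C)C)(C(C)C)C(C)C)CC(OC)OC | intermediate
20 | (Z)-alkenyllithium from 19 (Li in place of I; formed in the flask) | [Li]/C=C(/CC=C)[C@H](O[Si](C(C)C)(C(C)C)C(C)C)CC(OC)OC | intermediate
21 | (2R,4Z,6R)-8,8-dimethoxy-1-[3-methoxy-4-(triisopropylsilyloxy)phenyl]-2-methyl-5-(prop-2-en-1-yl)-6-(triisopropylsilyloxy)oct-4-en-3-one | C=CC/C(=C/C(=O)[C@H](C)Cc1ccc(O[Si](C(C)C)(C(C)C)C(C)C)c(OC)c1)[C@H](O[Si](C(C)C)(C(C)C)C(C)C)CC(OC)OC | intermediate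
22 | (3R,4Z,7R)-8-[3-methoxy-4-(triisopropylsilyloxy)phenyl]-7-methyl-6-oxo-4-(prop-2-en-1-yl)-3-(triisopropylsilyloxy)oct-4-enal (precursor of the key step) | C=CC/C(=C/C(=O)[C@H](C)Cc1ccc(O[Si](C(C)C)(C(C)C)C(C)C)c(OC)c1)[C@H](O[Si](C(C)C)(C(C)C)C(C)C)CC=O | intermediate
23 | (3R,6S)-6-hydroxy-6-{(2R)-1-[3-methoxy-4-(triisopropylsilyloxy)phenyl]propan-2-yl}-4-(prop-2-en-1-yl)-3-(triisopropylsilyloxy)cyclohex-4-en-1-one (product of the key step) | C=CCC1=C[C@@](O)([C@H](C)Cc2ccc(O[Si](C(C)C)(C(C)C)C(C)C)c(OC)c2)C(=O)C[C@H]1O[Si](C(C)C)(C(C)C)C(C)C | intermediate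
24 | dipotassium alkoxide–enolate of 23 (formed in the flask) | C=CCC1=C[C@@]([O-])([C@H](C)Cc2ccc(O[Si](C(C)C)(C(C)C)C(C)C)c(OC)c2)C([O-])=C[C@H]1O[Si](C(C)C)(C(C)C)C(C)C.[K+].[K+] | intermediate
25 | {[(1R,4S)-4,5-dimethoxy-4-{(2R)-1-[3-methoxy-4-(triisopropylsilyloxy)phenyl]propan-2-yl}-2-(prop-2-en-1-yl)cyclohexa-2,5-dien-1-yl]oxy}triisopropylsilane | C=CCC1=C[C@@](OC)([C@H](C)Cc2ccc(O[Si](C(C)C)(C(C)C)C(C)C)c(OC)c2)C(OC)=C[C@H]1O[Si](C(C)C)(C(C)C)C(C)C | intermediate
26 | (1R,4S)-4-[(2R)-1-(4-hydroxy-3-methoxyphenyl)propan-2-yl]-4,5-dimethoxy-2-(prop-2-en-1-yl)cyclohexa-2,5-dien-1-ol | C=CCC1=C[C@@](OC)([C@H](C)Cc2ccc(O)c(OC)c2)C(OC)=C[C@H]1O | intermediate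
27 | (4S)-4-[(2R)-1-(4-hydroxy-3-methoxyphenyl)propan-2-yl]-4,5-dimethoxy-2-(prop-2-en-1-yl)cyclohexa-2,5-dien-1-one | C=CCC1=C[C@@](OC)([C@H](C)Cc2ccc(O)c(OC)c2)C(OC)=CC1=O | target

Total step count: 16.
Longest linear sequence: 11 steps (steps 1–5 then 11–16 from vanillin; the branch from 9, steps 6–10 then 11–16, is equally long).

Steps most likely to fail

Step 13. The facial selectivity at C4 may be insufficient or reversed, because the catalyst has to override the bias of C8 and of the C1 centre in the forming ring. The aldehyde may also be lost through enolisation (β-elimination of the C1 silyloxy group, five-membered aldol closure), or the enone may isomerise from Z to E before ring closure. The fallback sets out from 22 and forms the same C4–C5 bond by reductive ketyl coupling. SmI2 in THF with t-BuOH at −78 °C (intramolecular pinacol cyclisation of the keto-aldehyde) should give the ring A 1,2-diol, 1-{(2R)-1-[3-methoxy-4-(triisopropylsilyloxy)phenyl]propan-2-yl}-5-(prop-2-en-1-yl)-4-(triisopropylsilyloxy)cyclohex-5-ene-1,2-diol F1. Parikh–Doering oxidation (SO3·pyridine, DMSO, i-Pr2NEt) can touch only its secondary C5 carbinol, so it comes back to the route at 23. The C4 configuration then rests on substrate control, and the (S) epimer would be separated at 23.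

Step 14. The enolate may be methylated on carbon C6 instead of oxygen, the hindered tertiary alkoxide may react incompletely, or silanolate may be eliminated from the enolate on warming. The fallback sets out from 23 and reaches the C5 enol ether by equilibration instead of enolate trapping:
- MeOTf with 2,6-di-tert-butyl-4-methylpyridine in CH2Cl2 methylates the tertiary alcohol alone to the C4 methyl ether ketone F2.
- Bu4NF buffered with AcOH removes both silyl groups to give the β-hydroxy ketone phenol F3.
- MnO2 oxidises its allylic C1 carbinol to the enolised 1,3-dione F4.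
- HC(OMe)3 and MeOH with catalytic camphorsulfonic acid form the vinylogous methyl ester under equilibrating conditions, which do not methylate the phenol.

This relies on the cross-conjugated 5-methoxy-2,5-dienone being more stable than its linearly conjugated regioisomer, and it comes back to the route at 27.

Step 11. The silyl group may migrate from oxygen to carbon (1,4-shift) in the (Z)-γ-silyloxy alkenyllithium, or the hindered alkenyllithium may enolise the amide instead of adding to it. The fallback sets out from 7 and replaces the organolithium by a chromium-mediated coupling: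
- LiBH4 (THF, MeOH, 0 °C) removes the auxiliary reductively to give the primary alcohol F5.
- Dess–Martin periodinane with NaHCO3 gives the aldehyde F6, which is used at once.
- Nozaki–Hiyama–Kishi coupling with iodide 19 (CrCl2, catalytic NiCl2, DMSO–THF) tolerates the silyl ether and the acetal, keeps the alkene geometry and gives the allylic alcohol F7 as both carbinol epimers.
- Dess–Martin oxidation comes back to the route at 21.

Further compounds
F1 | step 13 | 1-{(2R)-1-[3-methoxy-4-(triisopropylsilyloxy)phenyl]propan-2-yl}-5-(prop-2-en-1-yl)-4-(triisopropylsilyloxy)cyclohex-5-ene-1,2-diol (quaternary carbinol and silyloxy carbon as in 23, secondary carbinol unassigned) | C=CCC1=C[C@@](O)([C@H](C)Cc2ccc(O[Si](C(C)C)(C(C)C)C(C)C)c(OC)c2)C(O)C[C@H]1O[Si](C(C)C)(C(C)C)C(C)C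
F2 | step 14 | (3R,6S)-6-methoxy-6-{(2R)-1-[3-methoxy-4-(triisopropylsilyloxy)phenyl]propan-2-yl}-4-(prop-2-en-1-yl)-3-(triisopropylsilyloxy)cyclohex-4-en-1-one | C=CCC1=C[C@@](OC)([C@H](C)Cc2ccc(O[Si](C(C)C)(C(C)C)C(C)C)c(OC)c2)C(=O)C[C@H]1O[Si](C(C)C)(C(C)C)C(C)C
F3 | step 14 | (3R,6S)-3-hydroxy-6-[(2R)-1-(4-hydroxy-3-methoxyphenyl)propan-2-yl]-6-methoxy-4-(prop-2-en-1-yl)cyclohex-4-en-1-one | C=CCC1=C[C@@](OC)([C@H](C)Cc2ccc(O)c(OC)c2)C(=O)C[C@H]1O
F4 | step 14 | (4S)-5-hydroxy-4-[(2R)-1-(4-hydroxy-3-methoxyphenyl)propan-2-yl]-4-methoxy-2-(prop-2-en-1-yl)cyclohexa-2,5-dien-1-one (enol form of the 1,3-dione) | C=CCC1=C[C@@](OC)([C@H](C)Cc2ccc(O)c(OC)c2)C(O)=CC1=O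
F5 | step 11 | (2R)-3-[3-methoxy-4-(triisopropylsilyloxy)phenyl]-2-methylpropan-1-ol | OC[C@H](C)Cc1ccc(O[Si](C(C)C)(C(C)C)C(C)C)c(OC)c1
F6 | step 11 | (2R)-3-[3-methoxy-4-(triisopropylsilyloxy)phenyl]-2-methylpropanal | O=C[C@H](C)Cc1ccc(O[Si](C(C)C)(C(C)C)C(C)C)c(OC)c1
F7 | step 11 | (2R,4Z,6R)-8,8-dimethoxy-1-[3-methoxy-4-(triisopropylsilyloxy)phenyl]-2-methyl-5-(prop-2-en-1-yl)-6-(triisopropylsilyloxy)oct-4-en-3-ol (both C3 epimers) | C=CC/C(=C/C(O)[C@H](C)Cc1ccc(O[Si](C(C)C)(C(C)C)C(C)C)c(OC)c1)[C@H](O[Si](C(C)C)(C(C)C)C(C)C)CC(OC)OC
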